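**Plan**
Retrosynthesis: after removing C5–Cl and unmasking the C7 carbinol and the β-keto lactone, the bicycle is cut at C4a–C8a and O2–C1 in one retro-hetero-Diels–Alder step; the chain is then cut at C5–C6 (acetylide to aldehyde), C3–C4 (propargylation) and C7–C8 with C3'–C4' (Michael–Dieckmann), and the side chain at its two alkenes.
Forward: the lactone ring arises first, together with C7–C8; the chain is joined at C5–C6 and both carbinols are oxidised; the carbocycle and the pyran then close together, followed by chlorination and unmasking.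
Enabling feature (isochromene locants O2, C1–C8a; lactone C2'–C6'): the 4-alkylidene-4H-pyran (ring O2/C3/C4/C4a/C8a/C1 with exocyclic C4a=C5) is the [4+2] adduct of an acyl-allene oxadiene O2=C3–C4=C4a and a C8a=C1 enol ether after loss of alcohol, and sp3 C7 and C8 exclude aromatisation.
Stereochemistry: C7 comes from (R)-lactic acid through its cis dioxolanone (the new bond takes the place of the lactate hydrogen, so the (R)-acid is required); C8 comes from the topicity of the Michael addition; C6' from ethyl (S)-3-hydroxybutanoate; the side-chain centre from (S)-2-methylbutan-1-ol.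
Key step: step 18

Assumption: C3' is the enolisable methine of a β-keto lactone; the (3'R) epimer drawn for the target is taken to be the one reached under thermodynamic control in the last step.
Remark: the target locants are used for the corresponding atoms of all intermediates; enol ethers from step 7 onward are drawn E, the Z isomer being carried along because both converge in step 18.

Step 1
Reactants: 1 (R)-lactic acid
Product: 2 (2R,5R)-2-tert-butyl-5-methyl-1,3-dioxolan-4-one (cis)
Conditions: t-BuCHO, p-TsOH (cat.), H2SO4 (cat.), pentane, reflux, water separator; crystallisation at −78 °C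
Reagents that add atoms: pivalaldehyde, CC(C)(C)C=O
Why: Acid-catalysed acetalisation under equilibrating conditions should give mainly the cis dioxolanone, purified by crystallisation, so that the acetal carbon can later relay the lactate configuration (self-regeneration of stereocentres).

Step 2
Reactants: 3 ethyl (S)-3-hydroxybutanoate
Product: 4 (S)-3-hydroxy-N-methoxy-N-methylbutanamide
Conditions: MeNH(OMe)·HCl, i-PrMgCl, THF, −20 → 0 °C
Reagents that add atoms: N,O-dimethylhydroxylamine hydrochloride, CNOC.Cl
Why: Ester aminolysis by MeN(OMe)MgCl (Weinreb amide formation) is reliable for β-hydroxy esters and leaves the carbinol centre untouched; the amide is chosen because its α-hydrogens are much less acidic than those of the ester and because it acylates an enolate only once.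

Step 3
Reactants: 4 (S)-3-hydroxy-N-methoxy-N-methylbutanamide
Product: 5 (2S)-4-[methoxy(methyl)amino]-4-oxobutan-2-yl prop-2-enoate
Conditions: acryloyl chloride, Et3N, CH2Cl2, −20 → 0 °C
Reagents that add atoms: acryloyl chloride, C=CC(=O)Cl
Why: O-Acylation of the secondary alcohol by the acid chloride with an amine base proceeds with retention at carbon, and at low temperature β-elimination should not compete.

Step 4
Reactants: 5 (2S)-4-[methoxy(methyl)amino]-4-oxobutan-2-yl prop-2-enoate; 6 4,4-diethoxybut-1-ene
Product: 7 (2S)-4-[methoxy(methyl)amino]-4-oxobutan-2-yl (2E)-5,5-diethoxypent-2-enoate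
Conditions: second-generation Grubbs catalyst RuCl2(=CHPh)(H2IMes)(PCy3) (5 mol %), 6 (3 equiv), CH2Cl2, 40 °C
Reagents that add atoms: none
Why: Olefin cross-metathesis of the electron-poor acrylate with an excess of the unhindered terminal alkene should give the (E)-enoate selectively and tolerates the acetal and the amide.

Step 5
Reactants: 2 (2R,5R)-2-tert-butyl-5-methyl-1,3-dioxolan-4-one; 7 (2S)-4-[methoxy(methyl)amino]-4-oxobutan-2-yl (2E)-5,5-diethoxypent-2-enoate
Product: 10 lithium enolate of (2R,5S)-2-tert-butyl-5-{(1R)-3,3-diethoxy-1-[(6S)-4-hydroxy-6-methyl-2-oxo-5,6-dihydro-2H-pyran-3-yl]propyl}-5-methyl-1,3-dioxolan-4-one (crude salt), via Michael adduct ester enolate 8 (not isolated), via tetrahedral Claisen adduct 9 (not isolated)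
Conditions: 2, LiN(i-Pr)2, THF, −78 °C; then 7, −78 → −20 °C; MeOH, −20 °C; evaporation
Reagents that add atoms: lithium diisopropylamide, [Li+].CC(C)[N-]C(C)C
Why: Michael addition of the lithium dioxolanone enolate followed in the same flask by Dieckmann (intramolecular Claisen) acylation: the enoate is attacked from the enolate face anti to the tert-butyl group, which fixes C7 with overall retention of the lactate configuration; C8 is expected from a closed, lithium-bridged transition state in which the enoate C=C lies gauche to the enolate C=C on the O–Li side and the CH2CH(OEt)2 group is anti to the enolate C=C; and the ester enolate generated regiospecifically at C3' then closes the six-membered lactone on the Weinreb amide (6-enolendo-exo-trig), whose stable tetrahedral adduct releases the β-dicarbonyl enolate only on methanolysis.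

Step 6
Reactants: 10 lithium enolate of the β-keto lactone
Product: 11 (2R,5S)-2-tert-butyl-5-{(1R)-3,3-diethoxy-1-[(6S)-4-methoxy-6-methyl-2-oxo-5,6-dihydro-2H-pyran-3-yl]propyl}-5-methyl-1,3-dioxolan-4-one
Conditions: Me2SO4, K2CO3, acetone, 23 °C
Reagents that add atoms: dimethyl sulfate, COS(=O)(=O)OC
Why: O-Methylation of the β-keto lactone enolate by a hard electrophile should give the 4-methoxy-5,6-dihydropyran-2-one, the usual regiochemistry for 4-hydroxy-5,6-dihydropyran-2-ones, and because the enolate is never protonated the acidic dione cannot condense with the neighbouring acetal.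

Step 7
Reactants: 11 the acetal dioxolanone
Product: 12 (2R,5S)-2-tert-butyl-5-{(1R,2E)-3-ethoxy-1-[(6S)-4-methoxy-6-methyl-2-oxo-5,6-dihydro-2H-pyran-3-yl]prop-2-en-1-yl}-5-methyl-1,3-dioxolan-4-one
Conditions: TMSOTf, i-Pr2NEt, CH2Cl2, −20 → 0 °C
Reagents that add atoms: none
Why: The silyl triflate ionises the diethyl acetal to an oxocarbenium ion and the hindered amine removes a C8a proton (acetal-to-enol-ether elimination), giving the future dienophile, while the dioxolanone acetal (deactivated by its acyloxy oxygen) and the vinylogous carbonate should stay intact.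

Step 8
Reactants: 12 the enol ether dioxolanone
Product: 13 (6S)-3-[(1E,3R,4S)-1-ethoxy-4,5-dihydroxy-4-methylpent-1-en-3-yl]-4-methoxy-6-methyl-5,6-dihydro-2H-pyran-2-one
Conditions: LiBH4, THF, −20 → 0 °C; pH 7 buffer
Reagents that add atoms: none
Why: Borohydride should reduce the activated, acylal-type dioxolanone carbonyl much faster than the donor-deactivated vinylogous carbonate of the lactone, the hemiacetal collapsing with loss of pivalaldehyde to the primary–tertiary 1,2-diol without change at C7 or C8.

Step 9
Reactants: 13 the 1,2-diol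
Product: 14 (6S)-3-[(1E,3R,4S)-1-ethoxy-4-methyl-4,5-bis(triethylsilyloxy)pent-1-en-3-yl]-4-methoxy-6-methyl-5,6-dihydro-2H-pyran-2-one
Conditions: TESOTf, 2,6-lutidine, CH2Cl2, −78 → 0 °C
Reagents that add atoms: triethylsilyl trifluoromethanesulfonate, CC[Si](CC)(CC)OS(=O)(=O)C(F)(F)F
Why: Silyl triflate with 2,6-lutidine silylates both hydroxyls, the tertiary one included, under buffered conditions that enol ethers tolerate; the C7 ether is needed later to stop oxa-Michael addition of this oxygen to the ynone and the allene.

Step 10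
Reactants: 14 the bis(triethylsilyl) ether
Product: 15 (2S,3R,4E)-5-ethoxy-3-[(6S)-4-methoxy-6-methyl-2-oxo-5,6-dihydro-2H-pyran-3-yl]-2-methyl-2-[(triethylsilyl)oxy]pent-4-enal
Conditions: (COCl)2, DMSO, CH2Cl2, −78 → −30 °C; then Et3N, −78 → 0 °C
Reagents that add atoms: none
Why: Under Swern conditions the unhindered primary triethylsilyl ether is activated by chlorodimethylsulfonium chloride and oxidised directly to the aldehyde (oxidative desilylation) while the tertiary silyl ether should survive, and the aldehyde has no α-hydrogen, so C7 cannot epimerise.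

Step 11
Reactants: 16 (S)-2-methylbutan-1-ol
Product: 18 ethyl (2E,4S)-2,4-dimethylhex-2-enoate, via (S)-2-methylbutanal 17 (not isolated)
Conditions: TEMPO (cat.), PhI(OAc)2, CH2Cl2, 23 °C; then Ph3P=C(Me)CO2Et, 23 °C
Reagents that add atoms: ethyl 2-(triphenylphosphoranylidene)propanoate, CCOC(=O)C(C)=P(c1ccccc1)(c1ccccc1)c1ccccc1
Why: TEMPO-catalysed oxidation gives the configurationally fragile α-branched aldehyde, which is trapped at once by the stabilised ylide in an (E)-selective Wittig reaction, so the stereocentre is not exposed to base or isolation.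

Step 12
Reactants: 18 ethyl (2E,4S)-2,4-dimethylhex-2-enoate
Product: 19 (2E,4S)-2,4-dimethylhex-2-en-1-ol
Conditions: i-Bu2AlH, CH2Cl2, −78 °C
Reagents that add atoms: none
Why: 1,2-Reduction of the enoate by the aluminium hydride gives the allylic alcohol without touching the alkene or the stereocentre.

Step 13
Reactants: 19 (2E,4S)-2,4-dimethylhex-2-en-1-ol
Product: 21 (2E,4E,6S)-N-methoxy-N,4,6-trimethylocta-2,4-dienamide, via dimethylhexenal 20 (not isolated)
Conditions: MnO2, Ph3P=CHC(O)N(OMe)Me, CH2Cl2, 40 °C
Reagents that add atoms: N-methoxy-N-methyl-2-(triphenylphosphoranylidene)acetamide, CON(C)C(=O)C=P(c1ccccc1)(c1ccccc1)c1ccccc1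
Why: MnO2 oxidises the allylic alcohol to the enal, which is intercepted in situ by the stabilised amide ylide in an (E)-selective Wittig reaction (tandem oxidation–olefination).

Step 14
Reactants: 21 (2E,4E,6S)-N-methoxy-N,4,6-trimethylocta-2,4-dienamide
Product: 22 (2E,4E,6S)-4,6-dimethylocta-2,4-dienal
Conditions: i-Bu2AlH, THF, −78 °C
Reagents that add atoms: none
Why: Reduction of the Weinreb amide stops at the aldehyde because the chelated tetrahedral aluminium adduct persists until work-up.

Step 15
Reactants: 22 (2E,4E,6S)-4,6-dimethylocta-2,4-dienal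
Product: 23 (5E,7E,9S)-7,9-dimethylundeca-5,7-dien-1-yn-4-ol (both C4 epimers)
Conditions: propargyl bromide, Zn, THF/sat. aq NH4Cl, 0 °C
Reagents that add atoms: propargyl bromide, C#CCBr
Why: Barbier propargylation: the organozinc formed in situ adds 1,2 to the dienal through its allenyl form (SE2') to give the homopropargylic alcohol, whose carbinol centre need not be controlled because it is oxidised in step 17.

Step 16
Reactants: 23 (5E,7E,9S)-7,9-dimethylundeca-5,7-dien-1-yn-4-ol; 15 the α-silyloxy aldehyde
Product: 24 diol dienyl–C3H(OH)–C4H2–C4a≡C5–C6H(OH)–C7(Me)(OSiEt3)–C8H(lactone enol ether)–C8aH=C1H–OEt (carbinol epimers at C3 and C6)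
Conditions: 23, n-BuLi (2 equiv), THF, −78 → −40 °C; then 15, −78 °C; AcOH, −78 °C
Reagents that add atoms: none
Why: The alkoxide–acetylide dianion adds through its alkynyllithium carbon to the non-enolisable α-silyloxy aldehyde at −78 °C, much faster than to the vinylogous carbonate lactone, forming C5–C6; the carbinol configuration is irrelevant and the cold acidic quench forestalls 1,2-silyl migration.

Step 17
Reactants: 24 the propargylic and dienylic diol
Product: 25 skipped ynedione dienyl–C3(=O)–C4H2–C4a≡C5–C6(=O)–C7(Me)(OSiEt3)–C8H(lactone enol ether)–C8aH=C1H–OEt (crude)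
Conditions: Dess–Martin periodinane, NaHCO3, CH2Cl2, 0 → 23 °C; crude used at once
Reagents that add atoms: none
Why: Dess–Martin oxidation converts the propargylic and the dienylic carbinol into the two ketones under buffered conditions that spare both enol ethers and the silyl ether.

Step 18
Reactants: 25 the skipped ynedione
Product: 28 (7S,8R)-3-[(1E,3E,5S)-3,5-dimethylhepta-1,3-dien-1-yl]-8-[(6S)-4-methoxy-6-methyl-2-oxo-5,6-dihydro-2H-pyran-3-yl]-7-methyl-7-[(triethylsilyl)oxy]-7,8-dihydro-6H-isochromen-6-one, via acyl allene 26 (not isolated), via cycloadduct acetal 27 (not isolated)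
Conditions: Et3N (0.3 equiv), PhMe (0.005 M), 23 → 60 °C; then DBU, 23 °C
Reagents that add atoms: none
Why: Proposed new method: Et3N isomerises the skipped ynedione to the 1,3-diacyl allene 26 (deprotonation at C4, protonation at C5), whose C3 carbonyl and C4=C4a bond act as an electron-poor 1-oxadiene toward the tethered ethyl enol ether in an inverse-electron-demand hetero-Diels–Alder reaction, C8a bonding to the central allene carbon C4a and C1 to O2 while the orthogonal C4a=C5 bond remains as the exocyclic alkene; DBU then removes the vinylogously acidic C8a–H of adduct 27 and expels ethoxide from C1 (E1cB) to give C1=C8a. The closest known reactions are intramolecular inverse-demand hetero-Diels–Alder additions of enones and alkylidene-1,3-dicarbonyls to enol ethers, and the hetero-Diels–Alder dimerisation of allenyl ketones, in which an allenyl ketone serves as oxadiene through its C=O and proximal C=C. The carbocycle (C4a–C5–C6–C7–C8–C8a) closes by attack of C8a on the sp carbon C4a with the consumed C4=C4a bond outside the ring (6-exo-dig), and the pyran is the six-membered ring of the [4+2] adduct itself, completed by O2–C1 bonding (6-exo-trig on the oxocarbenium carbon if the addition is stepwise). No stereocentre of 28 is created: C8a and C1 of 27, set by the enol ether geometry and its approach relative to C8, are both erased by the elimination, and C7 (quaternary) and C8 (no activated hydrogen) are untouched. The step needs periselectivity (C3=O/C4=C4a rather than C6=O/C5=C4a or the side-chain dienone as heterodiene), regioselectivity (C8a to C4a) and chemoselectivity between the two enol ethers: the four-atom tether would turn the C6-carbonyl mode into a bridgehead-alkene bicycle and places only C4a within reach, the polarity match pairs the nucleophilic enol ether β-carbon with the doubly activated central allene carbon, and the lactone enol ether is a deactivated, fully substituted push–pull alkene. High dilution should suppress allenone dimerisation, and the C7 silyl ether blocks oxa-Michael closure to a 3(2H)-furanone.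

Step 19
Reactants: 28 the deschloro bicyclic core
Product: 29 (7S,8R)-5-chloro-3-[(1E,3E,5S)-3,5-dimethylhepta-1,3-dien-1-yl]-8-[(6S)-4-methoxy-6-methyl-2-oxo-5,6-dihydro-2H-pyran-3-yl]-7-methyl-7-[(triethylsilyl)oxy]-7,8-dihydro-6H-isochromen-6-one
Conditions: N-chlorosuccinimide, CH2Cl2, 0 → 23 °C, dark
Reagents that add atoms: N-chlorosuccinimide, O=C1CCC(=O)N1Cl
Why: Electrophilic chlorination by the N-chloroimide should occur at C5, the α-carbon of the vinylogous ester that receives electron density from O2 through both C3=C4 and C1=C8a and the position at which azaphilones are halogenated, in preference to the side-chain diene and the fully substituted lactone enol ether.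

Step 20
Reactants: 29 the 5-chloro silyl ether
Product: 30 (7S,8S)-5-chloro-3-[(1E,3E,5S)-3,5-dimethylhepta-1,3-dien-1-yl]-7-hydroxy-7-methyl-8-[(3R,6S)-6-methyl-2,4-dioxooxan-3-yl]-7,8-dihydro-6H-isochromen-6-one (CNP0584120.1)
Conditions: 2 M aq HCl, THF, 23 → 40 °C
Reagents that add atoms: water, O
Why: Aqueous acid cleaves the tertiary triethylsilyl ether and hydrolyses the vinylogous carbonate methyl enol ether (C-protonation at C3', addition of water at C4', loss of methanol) to the β-keto lactone, after which the labile C3' methine settles under thermodynamic control; the C8 descriptor changes from R to S only because C3' becomes sp3.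

**Compound list**
1 | (R)-lactic acid | C[C@@H](O)C(=O)O | starting material
2 | (2R,5R)-2-tert-butyl-5-methyl-1,3-dioxolan-4-one | C[C@H]1O[C@@H](C(C)(C)C)OC1=O | intermediate
3 | ethyl (S)-3-hydroxybutanoate | C[C@H](O)CC(=O)OCC | starting material
4 | (S)-3-hydroxy-N-methoxy-N-methylbutanamide | C[C@H](O)CC(=O)N(C)OC | intermediate
5 | (2S)-4-[methoxy(methyl)amino]-4-oxobutan-2-yl prop-2-enoate | C=CC(=O)O[C@@H](C)CC(=O)N(C)OC | intermediate
6 | 4,4-diethoxybut-1-ene | C=CCC(OCC)OCC | starting material
7 | (2S)-4-[methoxy(methyl)amino]-4-oxobutan-2-yl (2E)-5,5-diethoxypent-2-enoate | CCOC(OCC)C/C=C/C(=O)O[C@@H](C)CC(=O)N(C)OC | intermediate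
8 | Michael adduct, lithium ester enolate at C3' (not isolated) | C[C@@]1([C@H](CC(OCC)OCC)C=C([O-])O[C@@H](C)CC(=O)N(C)OC)O[C@@H](C(C)(C)C)OC1=O.[Li+] | intermediate
9 | tetrahedral Claisen adduct, lithium alkoxide of the cyclic N-methoxy-N-methyl hemiaminal at C4' (not isolated) | C[C@@]1([C@H](CC(OCC)OCC)C2C(=O)O[C@@H](C)CC2([O-])N(C)OC)O[C@@H](C(C)(C)C)OC1=O.[Li+] | intermediate
10 | lithium enolate of (2R,5S)-2-tert-butyl-5-{(1R)-3,3-diethoxy-1-[(6S)-4-hydroxy-6-methyl-2-oxo-5,6-dihydro-2H-pyran-3-yl]propyl}-5-methyl-1,3-dioxolan-4-one | C[C@@]1([C@H](CC(OCC)OCC)C2=C([O-])C[C@H](C)OC2=O)O[C@@H](C(C)(C)C)OC1=O.[Li+] | intermediate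
11 | (2R,5S)-2-tert-butyl-5-{(1R)-3,3-diethoxy-1-[(6S)-4-methoxy-6-methyl-2-oxo-5,6-dihydro-2H-pyran-3-yl]propyl}-5-methyl-1,3-dioxolan-4-one | C[C@@]1([C@H](CC(OCC)OCC)C2=C(OC)C[C@H](C)OC2=O)O[C@@H](C(C)(C)C)OC1=O | intermediate
12 | (2R,5S)-2-tert-butyl-5-{(1R,2E)-3-ethoxy-1-[(6S)-4-methoxy-6-methyl-2-oxo-5,6-dihydro-2H-pyran-3-yl]prop-2-en-1-yl}-5-methyl-1,3-dioxolan-4-one | C[C@@]1([C@H](/C=C/OCC)C2=C(OC)C[C@H](C)OC2=O)O[C@@H](C(C)(C)C)OC1=O | intermediate
13 | (6S)-3-[(1E,3R,4S)-1-ethoxy-4,5-dihydroxy-4-methylpent-1-en-3-yl]-4-methoxy-6-methyl-5,6-dihydro-2H-pyran-2-one | OC[C@@](C)(O)[C@H](/C=C/OCC)C1=C(OC)C[C@H](C)OC1=O | intermediate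
14 | (6S)-3-[(1E,3R,4S)-1-ethoxy-4-methyl-4,5-bis(triethylsilyloxy)pent-1-en-3-yl]-4-methoxy-6-methyl-5,6-dihydro-2H-pyran-2-one | CC[Si](CC)(CC)OC[C@@](C)(O[Si](CC)(CC)CC)[C@H](/C=C/OCC)C1=C(OC)C[C@H](C)OC1=O | intermediate
15 | (2S,3R,4E)-5-ethoxy-3-[(6S)-4-methoxy-6-methyl-2-oxo-5,6-dihydro-2H-pyran-3-yl]-2-methyl-2-[(triethylsilyl)oxy]pent-4-enal | O=C[C@@](C)(O[Si](CC)(CC)CC)[C@H](/C=C/OCC)C1=C(OC)C[C@H](C)OC1=O | intermediate
16 | (S)-2-methylbutan-1-ol | CC[C@H](C)CO | starting material
17 | (S)-2-methylbutanal (not isolated) | CC[C@H](C)C=O | intermediate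
18 | ethyl (2E,4S)-2,4-dimethylhex-2-enoate | CC[C@H](C)/C=C(C)/C(=O)OCC | intermediate
19 | (2E,4S)-2,4-dimethylhex-2-en-1-ol | CC[C@H](C)/C=C(C)/CO | intermediate
20 | (2E,4S)-2,4-dimethylhex-2-enal (not isolated) | CC[C@H](C)/C=C(C)/C=O | intermediate
21 | (2E,4E,6S)-N-methoxy-N,4,6-trimethylocta-2,4-dienamide | CC[C@H](C)/C=C(C)/C=C/C(=O)N(C)OC | intermediate
22 | (2E,4E,6S)-4,6-dimethylocta-2,4-dienal | CC[C@H](C)/C=C(C)/C=C/C=O | intermediate
23 | (5E,7E,9S)-7,9-dimethylundeca-5,7-dien-1-yn-4-ol (C4 epimers) | CC[C@H](C)/C=C(C)/C=C/C(O)CC#C | intermediate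
24 | C3,C6-diol with C4a≡C5 alkyne, C7 triethylsilyl ether, lactone methyl enol ether at C8 and C8a=C1 ethyl enol ether (carbinol epimers) | CC[C@H](C)/C=C(C)/C=C/C(O)CC#CC(O)[C@@](C)(O[Si](CC)(CC)CC)[C@H](/C=C/OCC)C1=C(OC)C[C@H](C)OC1=O | intermediate
25 | skipped ynedione (C3 and C6 ketones, C4 methylene, C4a≡C5) | CC[C@H](C)/C=C(C)/C=C/C(=O)CC#CC(=O)[C@@](C)(O[Si](CC)(CC)CC)[C@H](/C=C/OCC)C1=C(OC)C[C@H](C)OC1=O | intermediate
26 | 1,3-diacyl allene C3(=O)–C4H=C4a=C5H–C6(=O) with tethered enol ether (not isolated, both allene epimers) | CC[C@H](C)/C=C(C)/C=C/C(=O)C=C=CC(=O)[C@@](C)(O[Si](CC)(CC)CC)[C@H](/C=C/OCC)C1=C(OC)C[C@H](C)OC1=O | intermediate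
27 | hetero-Diels–Alder adduct, 1-ethoxy-1,8a-dihydro acetal of 28 (not isolated, C1/C8a epimers) | CC[C@H](C)/C=C(C)/C=C/C1=CC2=CC(=O)[C@@](C)(O[Si](CC)(CC)CC)[C@@H](C3=C(OC)C[C@H](C)OC3=O)C2C(OCC)O1 | intermediate
28 | (7S,8R)-3-[(1E,3E,5S)-3,5-dimethylhepta-1,3-dien-1-yl]-8-[(6S)-4-methoxy-6-methyl-2-oxo-5,6-dihydro-2H-pyran-3-yl]-7-methyl-7-[(triethylsilyl)oxy]-7,8-dihydro-6H-isochromen-6-one | CC[C@H](C)/C=C(C)/C=C/C1=CC2=CC(=O)[C@@](C)(O[Si](CC)(CC)CC)[C@@H](C3=C(OC)C[C@H](C)OC3=O)C2=CO1 | intermediate
29 | 5-chloro derivative of 28 | CC[C@H](C)/C=C(C)/C=C/C1=CC2=C(Cl)C(=O)[C@@](C)(O[Si](CC)(CC)CC)[C@@H](C3=C(OC)C[C@H](C)OC3=O)C2=CO1 | intermediate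
30 | (7S,8S)-5-chloro-3-[(1E,3E,5S)-3,5-dimethylhepta-1,3-dien-1-yl]-7-hydroxy-7-methyl-8-[(3R,6S)-6-methyl-2,4-dioxooxan-3-yl]-7,8-dihydro-6H-isochromen-6-one | CC[C@H](C)/C=C(C)/C=C/C1=CC2=C(Cl)C(=O)[C@@](C)(O)[C@@H]([C@@H]3C(=O)C[C@H](C)OC3=O)C2=CO1 | target

**Step count and risks**
Total steps: 20. Longest linear sequence: 14 steps (steps 2–10 and 16–20, from ethyl (S)-3-hydroxybutanoate).

Steps most likely to fail:

1. Step 18 (proposed new method). The acyl allene may be consumed by intermolecular hetero-Diels–Alder dimerisation, amine conjugate addition or cycloisomerisation before the tethered enol ether bonds to C4a, or the adduct may not lose ethanol cleanly. The fallback sets out from 25 and comes back at 28, making the same two bonds stepwise by polar, known reactions. Mild aqueous acid (PPTS, acetone–water, 0 °C) hydrolyses only the simple ethyl enol ether to give the aldehyde ynedione F1. DBU then promotes an intramolecular Michael addition of the aldehyde enolate to the activated C4a of the ynone/allenone (base-mediated carbocyclisation onto an alkynone) to give the cyclohexenone 1,5-keto aldehyde F2. Acid-catalysed cyclodehydration of the 1,5-dicarbonyl unit (TsOH, molecular sieves), the classical closure of the azaphilone pyran from a keto aldehyde, then gives 28.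

2. Step 5. Attack on the enoate β-carbon may occur with low facial selectivity, or from the face opposite to the one predicted by the closed transition state, giving the C8 epimer. The fallback sets out from 4 and comes back at 10, and moves the control element to the alkene geometry. 4,4-Diethoxybut-1-yne is lithiated (n-BuLi) and carboxylated (CO2) to 5,5-diethoxypent-2-ynoic acid F3. Esterification with 4 (DCC, DMAP) gives the ynoate F4, and semi-hydrogenation (H2, Pd/CaCO3 poisoned with Pb(OAc)2, quinoline) gives the (Z)-enoate F5. Under the conditions of step 5, F5 should present the other β-carbon face in the same lithium-bridged arrangement and deliver 10.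

3. Step 20. The chlorinated 4H-pyran chromophore may degrade in aqueous acid (hydration at C1, ring opening), or the freed C7 hydroxyl may translactonise, before the slow hydrolysis of the vinylogous carbonate is complete. The fallback sets out from 29 and comes back at 30, and avoids hydrolysis. HF·pyridine (THF/pyridine, 0 °C) removes the silyl ether to give the hydroxy methyl enol ether F6. The O-methyl group is then removed by SN2 attack of chloride (LiCl, DMSO, 50 °C), and mild acidification of the resulting lithium enolate gives 30.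

**Further compounds**
F1 | step 18 | aldehyde ynedione, C8a H2–C1HO in place of the ethyl enol ether of 25 | CC[C@H](C)/C=C(C)/C=C/C(=O)CC#CC(=O)[C@@](C)(O[Si](CC)(CC)CC)[C@H](CC=O)C1=C(OC)C[C@H](C)OC1=O
F2 | step 18 | cyclohexenone 1,5-keto aldehyde, C8a-formyl with C4a–CH2–C3(=O)-dienyl (C8a epimers) | CC[C@H](C)/C=C(C)/C=C/C(=O)CC1=CC(=O)[C@@](C)(O[Si](CC)(CC)CC)[C@@H](C2=C(OC)C[C@H](C)OC2=O)C1C=O
F3 | step 5 | 5,5-diethoxypent-2-ynoic acid | OC(=O)C#CCC(OCC)OCC
F4 | step 5 | (2S)-4-[methoxy(methyl)amino]-4-oxobutan-2-yl 5,5-diethoxypent-2-ynoate | CCOC(OCC)CC#CC(=O)O[C@@H](C)CC(=O)N(C)OC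
F5 | step 5 | (2S)-4-[methoxy(methyl)amino]-4-oxobutan-2-yl (2Z)-5,5-diethoxypent-2-enoate | CCOC(OCC)C/C=C\C(=O)O[C@@H](C)CC(=O)N(C)OC
F6 | step 20 | 7-hydroxy analogue of 29 (lactone still as methyl enol ether) | CC[C@H](C)/C=C(C)/C=C/C1=CC2=C(Cl)C(=O)[C@@](C)(O)[C@@H](C3=C(OC)C[C@H](C)OC3=O)C2=CO1
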